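## The problem

Germacrane numbering is used throughout: C1 is the ketone carbon, C4–C5 the epoxide, C6 the carbon bearing the lactone oxygen, C7=C11 the butenolide alkene, C8 the angelate carbinol, C10 the methyl-bearing carbon, C12 the lactone carbonyl and C13 the acetoxymethyl carbon. The target is a ten-membered carbocycle (C1–C10) fused along C6–C7 to a butenolide whose tetrasubstituted C7=C11 bond is exocyclic to the large ring, so a medium ring has to be closed whose only rigid elements are that planar lactone, the C1 carbonyl and whatever stands in for the trans-4,5-epoxide. There are five stereocentres: C4 and C5 arise together by syn addition to an (E)-alkene and can be governed by C6 through allylic 1,3-strain; C8 sits next to sp2 C7 and can feel C6 only across the butenolide plane; C10 is insulated from C6 by the C1–C5 chain in any open-chain precursor, so C6 and C10 each need reagent control. The fragile elements are C6–H (γ to the lactone carbonyl and allylic, hence base-labile, and able to expel the C13 acetate by vinylogous elimination), the angelate (isomerised to the tiglate by nucleophilic catalysts and acid), the C10 centre α to the ketone, and the epoxide (acid, Lewis acid, transannular opening). These exclude strong base once C6 is set and argue for bringing in epoxide, acetate and angelate late. The feature that opens the ring construction is that the C8 carbinol is bonded directly to C7, the β-carbon of the butenolide: C7–C8 is the bond made when a β-metallated butenolide adds to an aldehyde. Mucobromic acid supplies such a butenolide with a reactive bromide on C7 and a less reactive one on C11, exactly where C13 must finally stand.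

## Retrosynthesis

**Epoxide last.** The C4–O and C5–O bonds of 23 are cut to give the (E)-alkene 22. Carrying the epoxide earlier would expose it to chromium halides and palladium, and the (E)-alkene is one of the elements that stiffen the ring for closure. The precursor has two stereocentres fewer. The forward step must pick one alkene out of three and one face of it.

**C13 and its acetate.** The acetate of 22 comes from alcohol 21, and the C11–C13 bond of 21 from bromide 20 by cross-coupling with a hydroxymethyl-tin reagent. Installing C13 before ring closure would need a different butenolide building block. The C11 bromide is the residue that mucobromic acid leaves behind and it is inert in the ring closure. The coupling has to work on a hindered α-bromo lactone under neutral conditions.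

**Angelate.** The C8–O acyl bond of 20 is cut to carbinol 19. Acylating after cyclisation keeps the isomerisation-prone ester out of all organometallic steps. The forward step must not isomerise the (Z)-enoate and must not use free base.

**Ring closure (key).** The C7–C8 bond of 19 is cut to the open-chain keto-aldehyde 17, which keeps both bromides.
- The neighbouring ring bonds C8–C9 and C9–C10 are sp3–sp3 bonds without a handle.
- Cutting C5–C6 would set C6 during ring closure and give up reagent control over it.
- C7–C8 is the only ring bond that joins the butenolide's built-in leaving group to a heteroatom-bearing carbon.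

The precursor 17 is acyclic with two stereocentres. The forward reaction must metalate C7–Br and not C11–Br, add to the aldehyde and not the ketone, win against oligomerisation, and choose a face at C8.

**Oxidation level.** Keto-aldehyde 17 comes from diol 16 and this from the bis-silyl ether 15. The cut to follow needs an alkenylmetal, which a ketone or aldehyde would not survive. Both oxygens must be oxidised without a lactol intervening.

**Fragment union at C6.** The C5–C6 bond and the lactone O–C12 bond of 15 are cut to alkenyl iodide 9 and formyl ester 11. This joins two pieces of similar size at the only stereocentre of the butenolide, and the alkenyl-carbinol pattern allows catalytic enantioselective alkenyl transfer. Olefination at C4=C5 would raise an E/Z problem instead. The forward step needs an organometal mild enough for two vinylic bromides and a catalyst that sets C6. Ester 11 is the O-methylated open form of mucobromic acid 10.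

**C8–C10 and C1.** The silyl ethers of 9 come from diol 8, the C8 oxygen of 8 from hydroboration of the terminal alkene of 6, and the C1–C10 bond of 6 from aldehyde 4 and crotylboronate 5. The crotylation sets C10 by reagent control; the C1 carbinol made with it is later erased.

**C1–C5.** Aldehyde 4 comes from alcohol 3, and 3 from pent-4-yn-1-ol 1 by carbometalation. This forms the C4–methyl bond and the C5–iodine bond with (E) geometry in one operation.

## Roads not taken

**Alternative 1:** The cut is O–C6 and O–C13, that is, the butenolide ring itself. In the forward step Pd(OAc)2 with benzoquinone would let the C12 carboxylic acid attack C6 of a C6=C7–C11=C13 diene and acetate attack C13 of the resulting allylpalladium, giving the 13-acetoxy butenolide A1, which is the same compound as 22.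
- Merits: lactone, C6–O stereocentre and C13 acetate come from one catalytic operation, without tin or bromide. After ring formation this road is two steps shorter than the chosen one, and in that respect it is better.
- Weak points: the substrate would be a ten-membered ring in which C6=C7 is conjugated on one side with C4=C5 and on the other with the acrylic acid, so divalent palladium has more than one diene to choose from. C6 would be set by face selection on a flexible triene with only remote C8 and C10 to guide it. The C8 angelate is allylic to the diene and can be ionised by zerovalent palladium.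
- Comparison: the ten-membered ring still has to be made by some other reaction. The chosen plan sets against the shorter endgame that ring closure and butenolide come from one cheap building block and that C6 is fixed by a catalyst before cyclisation.

**Alternative 2:** The cut is C6–C7. In the forward step tin–lithium exchange at C6 of a thirteen-membered cyclic allyl ether would give an α-alkoxy carbanion that attacks C7 in a [2,3]-Wittig shift, breaks O–C12 and contracts the ring to the ten-membered carbinol A2.
- Merits: a thirteen-membered ether is easier to close than a ten-membered carbocycle, and the ordered five-membered transition state transmits configuration to C6 and C7 more predictably than an organochromium addition can promise for C8. On both counts this road is stronger.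
- Weak points: A2 is at the wrong oxidation level. C12 is a methylene, C7 is sp3, and the C7 stereocentre just made has to be destroyed when C7=C11 and the lactone carbonyl are introduced. It also needs a ketal, a silyl ether and a PMB ether, and alkyllithium conditions.
- Comparison: the chosen plan sets against it a butenolide that enters at its final oxidation level, four steps from ring closure to target, and no stereocentre built only to be removed.

**Alternative 3:** The cut is C1–C10. In the forward step a C10 alkenyl iodide would add to a C1 aldehyde under CrCl2 with catalytic NiCl2 to give the exo-methylene allylic alcohol A3, with epoxide, angelate, acetate and butenolide already in place.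
- Merits: the carbinol formed is later oxidised, so the ring closure has no stereochemical demand. This is a real advantage over the chosen closure, which must set C8. The closure also takes place far from the butenolide.
- Weak points: C10 would be created last, by oxidation to the exo-methylene enone and conjugate reduction, with only the ring to select the face and with an epimerisable centre in a base-sensitive molecule. The cyclisation must tolerate an epoxide and the allylic C13 acetate, which zerovalent nickel can ionise and chromium halides can open. The open-chain precursor carries four stereocentres and has to be built linearly.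
- Comparison: the chosen plan answers with a cyclisation substrate that has two stereocentres and no epoxide or allylic acetate, with C10 secured early by crotylation, and with a way to convert the unwanted C8 epimer into the wanted one.

Key step: step 10

Remark: the senses of induction quoted for (R)-TRIP (step 3) and (+)-MIB (step 7) are those shown with simple aldehydes; if either is reversed on these substrates, the enantiomeric catalyst is used with no other change.

## Route

Step 1
Reactants: 1 pent-4-yn-1-ol
Product: 3 (E)-5-iodo-4-methylpent-4-en-1-ol, via alkenylalane 2 (not isolated)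
Conditions: Me3Al (3 equiv), Cp2ZrCl2 (0.25 equiv), CH2Cl2, 0 °C to rt; then I2, THF, −30 to 0 °C
Reagents that add atoms: trimethylaluminium C[Al](C)C; iodine II
Why: Zirconium-catalysed carboalumination (Negishi) adds methyl and aluminium syn across the terminal alkyne with methyl on the internal carbon, the hydroxyl being carried as its aluminium alkoxide; iodinolysis of the alkenyl–aluminium bond goes with retention and gives the (E)-iodide.

Step 2
Reactants: 3 (E)-5-iodo-4-methylpent-4-en-1-ol
Product: 4 (E)-5-iodo-4-methylpent-4-enal
Conditions: Dess–Martin periodinane, NaHCO3, CH2Cl2, 0 °C to rt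
Reagents that add atoms: none
Why: Dess–Martin oxidation stops at the aldehyde and leaves the alkenyl iodide untouched.

Step 3
Reactants: 4 (E)-5-iodo-4-methylpent-4-enal; 5 (E)-crotylboronic acid pinacol ester
Product: 6 (3R,4S,7E)-8-iodo-3,7-dimethylocta-1,7-dien-4-ol
Conditions: (R)-TRIP (5 mol %), PhMe, −30 °C; aqueous work-up
Reagents that add atoms: none
Why: Chiral-phosphoric-acid-catalysed crotylboration runs through a closed chair (Zimmerman–Traxler) transition state, so the (E)-boronate gives the anti adduct; (R)-TRIP is expected to direct the crotyl group to the Re face of the aldehyde, which makes C4 S and the methyl-bearing C3 (C10 of the target) R. Only C10 is kept, since the carbinol is oxidised later.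

Step 4
Reactants: 6 (3R,4S,7E)-8-iodo-3,7-dimethylocta-1,7-dien-4-ol
Product: 8 (3R,4S,7E)-8-iodo-3,7-dimethyloct-7-ene-1,4-diol, via bis-borane 7 (not isolated)
Conditions: 9-BBN (2.5 equiv), THF, 0 °C to rt; then NaOH, H2O2, 0 °C
Reagents that add atoms: hydrogen peroxide OO
Why: 9-BBN hydroborates the monosubstituted alkene at its terminus and ignores the trisubstituted iodoalkene; the first equivalent is taken up by the hydroxyl as a borinate, and alkaline peroxide oxidises the C–B bond with retention and frees both oxygens.

Step 5
Reactants: 8 (3R,4S,7E)-8-iodo-3,7-dimethyloct-7-ene-1,4-diol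
Product: 9 (3R,4S,7E)-8-iodo-3,7-dimethyl-1,4-bis(triethylsilyloxy)oct-7-ene
Conditions: TESCl (2.5 equiv), imidazole, DMF, 0 °C to rt
Reagents that add atoms: chlorotriethylsilane CC[Si](Cl)(CC)CC
Why: Standard silylation of a primary and a secondary alcohol; triethylsilyl ethers survive tert-butyllithium at −78 °C and are later removed by buffered fluoride without base.

Step 6
Reactants: 10 mucobromic acid
Product: 11 methyl (2Z)-2,3-dibromo-4-oxobut-2-enoate
Conditions: TMSCHN2, PhMe/MeOH, 0 °C
Reagents that add atoms: (trimethylsilyl)diazomethane C[Si](C)(C)C=[N+]=[N-]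
Why: Mucobromic acid is in equilibrium with its open-chain (Z)-formyl acid, and O-methylation of that carboxylic acid traps the acyclic ester aldehyde, whereas acid-catalysed methanolysis would give the cyclic pseudo-ester; the (Z) geometry is that of the ring.

Step 7
Reactants: 9 (3R,4S,7E)-8-iodo-3,7-dimethyl-1,4-bis(triethylsilyloxy)oct-7-ene; 11 methyl (2Z)-2,3-dibromo-4-oxobut-2-enoate
Product: 15 (5R)-3,4-dibromo-5-[(1E,5S,6R)-2,6-dimethyl-5,8-bis(triethylsilyloxy)oct-1-en-1-yl]furan-2(5H)-one, via alkenyllithium 12 (not isolated), via alkenylzinc 13 (not isolated), via hydroxy ester 14 (not isolated)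
Conditions: t-BuLi (2 equiv), Et2O, −78 °C; EtZnCl (from Et2Zn and ZnCl2), −78 to 0 °C; TEEDA, (+)-MIB (10 mol %), PhMe; then 11, −20 to 0 °C; aq. NH4Cl
Reagents that add atoms: none
Why: Iodine–lithium exchange and transmetalation to zinc proceed with retention of the (E) geometry, and the β-amino-alcohol zinc catalyst transfers the alkenyl group (faster than ethyl) to one face of the aldehyde, (+)-MIB being the enantiomer expected to give the R carbinol; the zinc alkoxide then closes onto the cis ester to form the butenolide. Organozinc species leave the two vinylic bromides alone, which lithium or magnesium reagents would not.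

Step 8
Reactants: 15 (5R)-3,4-dibromo-5-[(1E,5S,6R)-2,6-dimethyl-5,8-bis(triethylsilyloxy)oct-1-en-1-yl]furan-2(5H)-one
Product: 16 (5R)-3,4-dibromo-5-[(1E,5S,6R)-5,8-dihydroxy-2,6-dimethyloct-1-en-1-yl]furan-2(5H)-one
Conditions: HF·pyridine, pyridine, THF, 0 °C to rt
Reagents that add atoms: none
Why: Buffered HF·pyridine cleaves both triethylsilyl ethers under weakly acidic conditions that can neither deprotonate C6–H nor displace the β-bromide of the furanone.

Step 9
Reactants: 16 (5R)-3,4-dibromo-5-[(1E,5S,6R)-5,8-dihydroxy-2,6-dimethyloct-1-en-1-yl]furan-2(5H)-one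
Product: 17 (3R,7E)-8-[(2R)-3,4-dibromo-5-oxo-2,5-dihydrofuran-2-yl]-3,7-dimethyl-4-oxooct-7-enal
Conditions: Dess–Martin periodinane (3 equiv), NaHCO3, CH2Cl2, 0 °C to rt
Reagents that add atoms: none
Why: With excess Dess–Martin periodinane both hydroxyls are bound to iodine before either is oxidised, so the new aldehyde finds no free C1 hydroxyl with which to form a lactol and the 1,4-diol goes to the keto-aldehyde; the buffered, non-basic medium spares the C10 centre and C6–H.

Step 10
Reactants: 17 (3R,7E)-8-[(2R)-3,4-dibromo-5-oxo-2,5-dihydrofuran-2-yl]-3,7-dimethyl-4-oxooct-7-enal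
Product: 19 (4S,6R,10E,11aR)-3-bromo-4-hydroxy-6,10-dimethyl-5,6,8,9-tetrahydro-4H-cyclodeca[b]furan-2,7(11aH)-dione, via alkenylchromium 18 (not isolated)
Conditions: CrCl2 (10 equiv), NiCl2 (0.1 equiv), DMSO, rt, 0.002 M, slow addition of 17
Reagents that add atoms: none
Why: Zerovalent nickel, formed from NiCl2 by CrCl2, inserts into the C7–Br bond, which as the β-halide of a vinylogous acyl bromide is far more reactive than C11–Br; the alkenyl group passes to trivalent chromium, and alkenylchromium 18 adds to the C8 aldehyde through a four-centre transition state with the aldehyde oxygen on chromium. The closest known reaction type is the Nozaki–Hiyama–Kishi macrocyclisation of alkenyl halides, β-halo enoates included, onto tethered aldehydes. The ten-membered carbocycle closes in the 10-exo-trig mode by attack of C7 on the carbonyl carbon. Chemoselectivity rests on the reagent: organochromium species add to aldehydes but not to the C1 ketone or the lactone, and the covalent C–Cr bond does not expel the C6 lactone oxygen. The (E)-C4=C5 alkene, the planar butenolide and sp2 C1 cut down the rotatable ring bonds, and high dilution with slow addition suppresses intermolecular coupling. The new C8 centre is controlled by C6, which holds the tether on the C5 face of the butenolide plane, so the aldehyde can stagger about the forming C7–C8 bond in two ways only, with C8–H or with C8–O(Cr) on the open face beside H6. The planned 8S carbinol 19 has C8–H on that face; the substrate does not guarantee this preference over the arrangement that puts the chromium alkoxide there, so the 8R epimer is given a way back to 19 in the closing section.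

Step 11
Reactants: 19 (4S,6R,10E,11aR)-3-bromo-4-hydroxy-6,10-dimethyl-5,6,8,9-tetrahydro-4H-cyclodeca[b]furan-2,7(11aH)-dione
Product: 20 (4S,6R,10E,11aR)-3-bromo-6,10-dimethyl-2,7-dioxo-2,4,5,6,7,8,9,11a-octahydrocyclodeca[b]furan-4-yl (2Z)-2-methylbut-2-enoate
Conditions: angelic acid, 2,4,6-trichlorobenzoyl chloride, Et3N (1 equiv), PhMe, rt; then 19, PhMe, 80 °C
Reagents that add atoms: angelic acid C/C=C(/C)C(=O)O
Why: Acylation by the mixed 2,4,6-trichlorobenzoic angelic anhydride (Yamaguchi-type) without DMAP and without free amine, conditions under which angelates are not isomerised to tiglates and C6–H is not deprotonated; the C8–O bond is not broken, so 8S is retained.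

Step 12
Reactants: 20 (4S,6R,10E,11aR)-3-bromo-6,10-dimethyl-2,7-dioxo-2,4,5,6,7,8,9,11a-octahydrocyclodeca[b]furan-4-yl (2Z)-2-methylbut-2-enoate
Product: 21 (4S,6R,10E,11aR)-3-(hydroxymethyl)-6,10-dimethyl-2,7-dioxo-2,4,5,6,7,8,9,11a-octahydrocyclodeca[b]furan-4-yl (2Z)-2-methylbut-2-enoate
Conditions: Bu3SnCH2OH (1.5 equiv), Pd(PPh3)4 (10 mol %), 1,4-dioxane, 85 °C
Reagents that add atoms: (tributylstannyl)methanol CCCC[Sn](CCCC)(CCCC)CO
Why: Stille coupling in its hydroxymethylating form: zerovalent palladium inserts into the only remaining C(sp2)–Br bond and the stannane transfers its hydroxymethyl group; the neutral conditions spare C6–H, the angelate and the ketone.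

Step 13
Reactants: 21 (4S,6R,10E,11aR)-3-(hydroxymethyl)-6,10-dimethyl-2,7-dioxo-2,4,5,6,7,8,9,11a-octahydrocyclodeca[b]furan-4-yl (2Z)-2-methylbut-2-enoate
Product: 22 (4S,6R,10E,11aR)-3-(acetoxymethyl)-6,10-dimethyl-2,7-dioxo-2,4,5,6,7,8,9,11a-octahydrocyclodeca[b]furan-4-yl (2Z)-2-methylbut-2-enoate
Conditions: Ac2O, pyridine, CH2Cl2, 0 °C
Reagents that add atoms: acetic anhydride CC(=O)OC(C)=O
Why: Acetylation of the primary allylic alcohol with acetic anhydride and pyridine at 0 °C, mild enough to avoid deprotonation at C6.

Step 14
Reactants: 22 (4S,6R,10E,11aR)-3-(acetoxymethyl)-6,10-dimethyl-2,7-dioxo-2,4,5,6,7,8,9,11a-octahydrocyclodeca[b]furan-4-yl (2Z)-2-methylbut-2-enoate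
Product: 23 (4R,5R,6S,8S,10R)-13-acetoxy-8-angeloyloxy-4,5-epoxy-1-oxogermacr-7(11)-en-12,6-olide (CNP0229937.2)
Conditions: dimethyldioxirane, acetone, −20 to 0 °C
Reagents that add atoms: dimethyldioxirane CC1(C)OO1
Why: Dimethyldioxirane epoxidises the only electron-rich alkene; the angelate and butenolide alkenes are electron-poor, and a dioxirane does not bring about Baeyer–Villiger oxidation of the ketone. Allylic 1,3-strain between the C4 methyl and C6 keeps C6–H in the alkene plane, so C7 and the ring cover one face and the reagent adds syn from the open face that carries the lactone oxygen, which gives the trans-epoxide with 4R,5R.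

## Compound list

1 | pent-4-yn-1-ol | C#CCCCO | starting material
2 | alkenylalane: dimethyl[(1E)-5-(dimethylaluminooxy)-2-methylpent-1-en-1-yl]aluminium | C[Al](C)OCCC/C(C)=C/[Al](C)C | intermediate
3 | (E)-5-iodo-4-methylpent-4-en-1-ol | OCCC/C(C)=C/I | intermediate
4 | (E)-5-iodo-4-methylpent-4-enal | O=CCC/C(C)=C/I | intermediate
5 | (E)-crotylboronic acid pinacol ester | C/C=C/CB1OC(C)(C)C(C)(C)O1 | starting material
6 | (3R,4S,7E)-8-iodo-3,7-dimethylocta-1,7-dien-4-ol | C=C[C@@H](C)[C@@H](O)CC/C(C)=C/I | intermediate
7 | bis-borane: 8 with a 9-borabicyclo[3.3.1]nonan-9-yl group on C1 in place of OH and a second one on the C4 oxygen | C1CCC2CCCC1B2CC[C@@H](C)[C@@H](OB1C2CCCC1CCC2)CC/C(C)=C/I | intermediate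
8 | (3R,4S,7E)-8-iodo-3,7-dimethyloct-7-ene-1,4-diol | OCC[C@@H](C)[C@@H](O)CC/C(C)=C/I | intermediate
9 | (3R,4S,7E)-8-iodo-3,7-dimethyl-1,4-bis(triethylsilyloxy)oct-7-ene | CC[Si](CC)(CC)OCC[C@@H](C)[C@@H](O[Si](CC)(CC)CC)CC/C(C)=C/I | intermediate
10 | mucobromic acid (3,4-dibromo-5-hydroxyfuran-2(5H)-one) | OC1OC(=O)C(Br)=C1Br | starting material
11 | methyl (2Z)-2,3-dibromo-4-oxobut-2-enoate | COC(=O)/C(Br)=C(/Br)C=O | intermediate
12 | alkenyllithium: [(1E,5S,6R)-2,6-dimethyl-5,8-bis(triethylsilyloxy)oct-1-en-1-yl]lithium | CC[Si](CC)(CC)OCC[C@@H](C)[C@@H](O[Si](CC)(CC)CC)CC/C(C)=C/[Li] | intermediate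
13 | alkenylzinc: ethyl[(1E,5S,6R)-2,6-dimethyl-5,8-bis(triethylsilyloxy)oct-1-en-1-yl]zinc | CC[Si](CC)(CC)OCC[C@@H](C)[C@@H](O[Si](CC)(CC)CC)CC/C(C)=C/[Zn]CC | intermediate
14 | hydroxy ester: methyl (2Z,4R,5E,9S,10R)-2,3-dibromo-4-hydroxy-6,10-dimethyl-9,12-bis(triethylsilyloxy)dodeca-2,5-dienoate (formed as its zinc alkoxide) | CC[Si](CC)(CC)OCC[C@@H](C)[C@@H](O[Si](CC)(CC)CC)CC/C(C)=C/[C@@H](O)/C(Br)=C(/Br)C(=O)OC | intermediate
15 | (5R)-3,4-dibromo-5-[(1E,5S,6R)-2,6-dimethyl-5,8-bis(triethylsilyloxy)oct-1-en-1-yl]furan-2(5H)-one | CC[Si](CC)(CC)OCC[C@@H](C)[C@@H](O[Si](CC)(CC)CC)CC/C(C)=C/[C@H]1OC(=O)C(Br)=C1Br | intermediate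
16 | (5R)-3,4-dibromo-5-[(1E,5S,6R)-5,8-dihydroxy-2,6-dimethyloct-1-en-1-yl]furan-2(5H)-one | OCC[C@@H](C)[C@@H](O)CC/C(C)=C/[C@H]1OC(=O)C(Br)=C1Br | intermediate
17 | (3R,7E)-8-[(2R)-3,4-dibromo-5-oxo-2,5-dihydrofuran-2-yl]-3,7-dimethyl-4-oxooct-7-enal | O=CC[C@@H](C)C(=O)CC/C(C)=C/[C@H]1OC(=O)C(Br)=C1Br | intermediate
18 | alkenylchromium: 17 with a dichlorochromium group in place of the bromine on C7 (C3 of the dihydrofuranyl ring) | O=CC[C@@H](C)C(=O)CC/C(C)=C/[C@H]1OC(=O)C(Br)=C1[Cr](Cl)Cl | intermediate
19 | (4S,6R,10E,11aR)-3-bromo-4-hydroxy-6,10-dimethyl-5,6,8,9-tetrahydro-4H-cyclodeca[b]furan-2,7(11aH)-dione (germacrane locants: 6R,8S,10R; 11-bromo, 8-hydroxy, 1-oxo, 4E) | O[C@H]1C[C@@H](C)C(=O)CC/C(C)=C/[C@H]2OC(=O)C(Br)=C12 | intermediate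
20 | (4S,6R,10E,11aR)-3-bromo-6,10-dimethyl-2,7-dioxo-2,4,5,6,7,8,9,11a-octahydrocyclodeca[b]furan-4-yl (2Z)-2-methylbut-2-enoate (8-angelate of 19) | C/C=C(/C)C(=O)O[C@H]1C[C@@H](C)C(=O)CC/C(C)=C/[C@H]2OC(=O)C(Br)=C12 | intermediate
21 | (4S,6R,10E,11aR)-3-(hydroxymethyl)-6,10-dimethyl-2,7-dioxo-2,4,5,6,7,8,9,11a-octahydrocyclodeca[b]furan-4-yl (2Z)-2-methylbut-2-enoate | C/C=C(/C)C(=O)O[C@H]1C[C@@H](C)C(=O)CC/C(C)=C/[C@H]2OC(=O)C(CO)=C12 | intermediate
22 | (4S,6R,10E,11aR)-3-(acetoxymethyl)-6,10-dimethyl-2,7-dioxo-2,4,5,6,7,8,9,11a-octahydrocyclodeca[b]furan-4-yl (2Z)-2-methylbut-2-enoate | C/C=C(/C)C(=O)O[C@H]1C[C@@H](C)C(=O)CC/C(C)=C/[C@H]2OC(=O)C(COC(C)=O)=C12 | intermediate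
23 | (4R,5R,6S,8S,10R)-13-acetoxy-8-angeloyloxy-4,5-epoxy-1-oxogermacr-7(11)-en-12,6-olide (CNP0229937.2) | C/C=C(/C)C(=O)O[C@H]1C[C@@H](C)C(=O)CC[C@@]2(C)O[C@@H]2[C@H]2OC(=O)C(COC(C)=O)=C12 | target

## Step count and least certain steps

Total: 14 steps. Longest linear sequence: 13 steps (steps 1–5 and 7–14; step 6 is a one-step branch).

**Step 10 (key step).** The most likely failure is poor or reversed facial selectivity at C8. The bulky chromium alkoxide may prefer the open face beside H6 and give the 8R carbinol. Premature protonation of the alkenylchromium and oligomerisation are lesser risks. The fallback sets out from 17 and returns at 19. If the cyclisation gives mainly the epimer (4R,6R,10E,11aR)-3-bromo-4-hydroxy-6,10-dimethyl-5,6,8,9-tetrahydro-4H-cyclodeca[b]furan-2,7(11aH)-dione F1, this alcohol would be oxidised with Dess–Martin periodinane to the C8 ketone (6R,10E,11aR)-3-bromo-6,10-dimethyl-5,6,8,9-tetrahydrocyclodeca[b]furan-2,4,7(11aH)-trione F2, and the ketone reduced under Luche conditions (NaBH4, CeCl3, MeOH, −78 °C). The conjugated C8 carbonyl should be reduced ahead of the saturated, α-branched C1 ketone. Hydride entering from the open face beside H6 places H8 there, which is 19. C8 is then set by hydride addition to a closed ring and not by the C–C bond formation.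

**Step 7.** The most likely failure is erosion of enantioselectivity at C6. The aldehyde is very electrophilic and carries a cis ester that can chelate zinc, so uncatalysed alkenyl transfer may compete; ethyl transfer is a second risk. The fallback sets out from 9 and returns at 15.
- Iodine–lithium exchange and formylation with DMF would give the enal (2E,6S,7R)-3,7-dimethyl-6,9-bis(triethylsilyloxy)non-2-enal F3.
- Zinc–ProPhenol-catalysed addition of methyl propiolate, a reaction whose scope is centred on enals, would set C6 in methyl (4R,5E,9S,10R)-4-hydroxy-6,10-dimethyl-9,12-bis(triethylsilyloxy)dodec-5-en-2-ynoate F4. The ligand enantiomer is chosen for 4R.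
- Pd(PPh3)4-catalysed syn addition of Me3SnSnMe3 to the ynoate would give methyl (2Z,4R,5E,9S,10R)-4-hydroxy-6,10-dimethyl-9,12-bis(triethylsilyloxy)-2,3-bis(trimethylstannyl)dodeca-2,5-dienoate F5.
- Double bromodestannylation with NBS at low temperature, which spares the trisubstituted alkene, and lactonisation under PPTS would deliver 15.

**Step 9.** The most likely failure is cyclisation of the first-formed hydroxy aldehyde to a lactol and its over-oxidation to a γ-lactone. Epimerisation at C10 is the second risk. The fallback sets out from 16 and returns at 17.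
- Selective silylation of the primary hydroxyl (TBSCl, imidazole, −20 °C) would give (5R)-3,4-dibromo-5-[(1E,5S,6R)-8-(tert-butyldimethylsilyloxy)-5-hydroxy-2,6-dimethyloct-1-en-1-yl]furan-2(5H)-one F6.
- Dess–Martin oxidation would give the ketone (5R)-3,4-dibromo-5-[(1E,6R)-8-(tert-butyldimethylsilyloxy)-2,6-dimethyl-5-oxooct-1-en-1-yl]furan-2(5H)-one F7.
- HF·pyridine would free (5R)-3,4-dibromo-5-[(1E,6R)-8-hydroxy-2,6-dimethyl-5-oxooct-1-en-1-yl]furan-2(5H)-one F8. Its cyclic hemiketal is a tertiary alcohol and cannot be oxidised to a lactone.
- A second Dess–Martin oxidation would give 17.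

**Step 12.** The most likely failure is slow transfer of the sp3 hydroxymethyl group to palladium at the hindered α-position of the lactone. Butyl transfer, loss of bromine by reduction, or ionisation of the allylic angelate could then take over. The fallback sets out from 20 and returns at 21. Palladium-catalysed reductive carbonylation (CO, Bu3SnH added slowly, Pd(PPh3)4, PhMe, 50 °C) would give the aldehyde (4S,6R,10E,11aR)-3-formyl-6,10-dimethyl-2,7-dioxo-2,4,5,6,7,8,9,11a-octahydrocyclodeca[b]furan-4-yl (2Z)-2-methylbut-2-enoate F9. NaBH(OAc)3 would reduce the aldehyde in the presence of the C1 ketone to 21. The one-carbon unit then comes from CO and not from a tin reagent.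

**Step 14.** The most likely failure is loss of facial selectivity if a second ring conformer with the other alkene face exposed is populated. Slow epoxidation of the angelate is a lesser risk. The fallback sets out from 22 and returns at 23 and makes no new compound (F0). The substrate-controlled dioxirane would be replaced by reagent control in a Shi epoxidation (D-fructose-derived ketone, Oxone, buffered, 0 °C, short contact time). Its intrinsic preference for a trans-type trisubstituted alkene is the (R,R)-epoxide required here.

## Further compounds

F1 | step 10 | (4R,6R,10E,11aR)-3-bromo-4-hydroxy-6,10-dimethyl-5,6,8,9-tetrahydro-4H-cyclodeca[b]furan-2,7(11aH)-dione (C8 epimer of 19) | O[C@@H]1C[C@@H](C)C(=O)CC/C(C)=C/[C@H]2OC(=O)C(Br)=C12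
F2 | step 10 | (6R,10E,11aR)-3-bromo-6,10-dimethyl-5,6,8,9-tetrahydrocyclodeca[b]furan-2,4,7(11aH)-trione | O=C1C[C@@H](C)C(=O)CC/C(C)=C/[C@H]2OC(=O)C(Br)=C12
F3 | step 7 | (2E,6S,7R)-3,7-dimethyl-6,9-bis(triethylsilyloxy)non-2-enal | CC[Si](CC)(CC)OCC[C@@H](C)[C@@H](O[Si](CC)(CC)CC)CC/C(C)=C/C=O
F4 | step 7 | methyl (4R,5E,9S,10R)-4-hydroxy-6,10-dimethyl-9,12-bis(triethylsilyloxy)dodec-5-en-2-ynoate | CC[Si](CC)(CC)OCC[C@@H](C)[C@@H](O[Si](CC)(CC)CC)CC/C(C)=C/[C@@H](O)C#CC(=O)OC
F5 | step 7 | methyl (2Z,4R,5E,9S,10R)-4-hydroxy-6,10-dimethyl-9,12-bis(triethylsilyloxy)-2,3-bis(trimethylstannyl)dodeca-2,5-dienoate | CC[Si](CC)(CC)OCC[C@@H](C)[C@@H](O[Si](CC)(CC)CC)CC/C(C)=C/[C@@H](O)/C([Sn](C)(C)C)=C(/[Sn](C)(C)C)C(=O)OC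
F6 | step 9 | (5R)-3,4-dibromo-5-[(1E,5S,6R)-8-(tert-butyldimethylsilyloxy)-5-hydroxy-2,6-dimethyloct-1-en-1-yl]furan-2(5H)-one | CC(C)(C)[Si](C)(C)OCC[C@@H](C)[C@@H](O)CC/C(C)=C/[C@H]1OC(=O)C(Br)=C1Br
F7 | step 9 | (5R)-3,4-dibromo-5-[(1E,6R)-8-(tert-butyldimethylsilyloxy)-2,6-dimethyl-5-oxooct-1-en-1-yl]furan-2(5H)-one | CC(C)(C)[Si](C)(C)OCC[C@@H](C)C(=O)CC/C(C)=C/[C@H]1OC(=O)C(Br)=C1Br
F8 | step 9 | (5R)-3,4-dibromo-5-[(1E,6R)-8-hydroxy-2,6-dimethyl-5-oxooct-1-en-1-yl]furan-2(5H)-one | OCC[C@@H](C)C(=O)CC/C(C)=C/[C@H]1OC(=O)C(Br)=C1Br
F9 | step 12 | (4S,6R,10E,11aR)-3-formyl-6,10-dimethyl-2,7-dioxo-2,4,5,6,7,8,9,11a-octahydrocyclodeca[b]furan-4-yl (2Z)-2-methylbut-2-enoate | C/C=C(/C)C(=O)O[C@H]1C[C@@H](C)C(=O)CC/C(C)=C/[C@H]2OC(=O)C(C=O)=C12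
F0 | step 14 | none | none
A1 | alternative 1 | (6R,8S,10R)-13-acetoxy-8-angeloyloxy-1-oxogermacra-4E,7(11)-dien-12,6-olide (identical with 22) | C/C=C(/C)C(=O)O[C@H]1C[C@@H](C)C(=O)CC/C(C)=C/[C@H]2OC(=O)C(COC(C)=O)=C12
A2 | alternative 2 | ten-membered C6 carbinol with C1 ethylene ketal, C8 tert-butyldimethylsilyl ether, (E)-C4=C5 alkene and a 3-(4-methoxybenzyloxy)prop-1-en-2-yl group on C7 | C=C(COCc1ccc(OC)cc1)[C@H]1[C@H](O)/C=C(C)/CCC2(OCCO2)[C@H](C)C[C@@H]1O[Si](C)(C)C(C)(C)C
A3 | alternative 3 | ten-membered C1 carbinol with C10 exo-methylene, 4,5-epoxide, 8-angelate, 13-acetate and the butenolide in place | C/C=C(/C)C(=O)O[C@H]1CC(=C)[C@H](O)CC[C@@]2(C)O[C@@H]2[C@H]2OC(=O)C(COC(C)=O)=C12
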